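**Retrosynthetic overview**

- The strategy rests on the 3,4-dihydro-2H-pyran ring (O1, C2 guaiacyl, C3 CH2OAc, C4 H2, C5 benzofuran-2-yl, C6 enol ether CH). Each of these atoms maps onto a separate handle of a 2-aryl-6-hydroxy-2H-pyran-3(6H)-one: carbinol carbon (C2), ketone (C3), enone (C4=C5) and lactol (C6).
- Disconnections, backwards: C5=C6 by loss of methanol from a C6 methyl acetal; C3–CH2OAc from the C3 ketone by methoxymethylenation, hydrolysis and equilibration to the C2,C3-trans aldehyde; C5–benzofuran C2 by rhodium-catalysed 1,4-addition of a benzofuran-2-ylboronate to the enone.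
- The pyranone comes from an (S)-aryl(2-furyl)methanol by Achmatowicz oxidative ring expansion (forms O1–C6). The carbinol comes from silylated vanillin and 2-lithiofuran, followed by kinetic resolution.
- Ring order: the furan ring of the benzofuran is closed first, in a separate fragment (Sonogashira coupling, 5-endo-dig cyclisation, C2–H borylation). The pyran ring then arises by ring expansion of the furan of the carbinol, and the two parts are joined at C5.

Key step: step 4

Remark: the sense of the kinetic resolution is assigned by analogy with secondary allylic alcohols (furan C2=C3 as the olefin). C6 anomers, the C5 configuration and the enol ether geometry are drawn as the expected major forms; all three are erased before the target.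

Abbreviations: Ar = 4-(tert-butyldimethylsilyloxy)-3-methoxyphenyl; Bf = 6-acetyl-5-hydroxy-1-benzofuran-2-yl; Bpin = 4,4,5,5-tetramethyl-1,3,2-dioxaborolan-2-yl.

**Route**

Step 1
Reactants: 1 vanillin
Product: 2 4-(tert-butyldimethylsilyloxy)-3-methoxybenzaldehyde
Conditions: TBSCl, imidazole, DMF, 0 °C → rt
Reagents that add atoms: tert-butyldimethylsilyl chloride, CC(C)(C)[Si](C)(C)Cl
Why: Imidazole-promoted O-silylation of a phenol is routine and masks the phenol for the later furan oxidation; no stereocentre is formed.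

Step 2
Reactants: 3 furan; 2 4-(tert-butyldimethylsilyloxy)-3-methoxybenzaldehyde
Product: 5 rac-Ar(furan-2-yl)methanol, via 2-furyllithium 4 (not isolated)
Conditions: furan, n-BuLi, THF, 0 °C; then 2, −78 °C; then H2O
Reagents that add atoms: none
Why: Furan is lithiated cleanly at C2 and the organolithium adds 1,2 to the non-enolisable aldehyde (organolithium addition to a carbonyl), giving the racemic carbinol.

Step 3
Reactants: 5 rac-Ar(furan-2-yl)methanol
Product: 6 (S)-Ar(furan-2-yl)methanol
Conditions: Ti(OiPr)4 (20 mol%), D-(−)-diisopropyl tartrate (24 mol%), t-BuOOH (0.6 equiv), 4 Å MS, CH2Cl2, −20 °C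
Reagents that add atoms: none
Why: Sharpless-type kinetic resolution of a 2-furylcarbinol, in which the titanium tartrate/t-BuOOH system treats the furan C2=C3 bond as the olefin of a secondary allylic alcohol, so that with the D-tartrate the (R)-enantiomer should be oxidised to a pyranone and removed by chromatography while the slow (S)-enantiomer is recovered with an enantiomeric purity that rises as conversion passes the halfway point.

Step 4
Reactants: 6 (S)-Ar(furan-2-yl)methanol
Product: 8 (2S)-2-Ar-6-hydroxy-2H-pyran-3(6H)-one (C6 anomers), via Z-ene-dione 7 (not isolated)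
Conditions: NBS (1.05 equiv), NaHCO3, NaOAc, THF/H2O (4:1), 0 °C
Reagents that add atoms: water, O
Why: NBS attacks the furan at C5 as an electrophile and water adds at C2 (oxidative 2,5-addition), and the resulting 2,5-dihydrofuran collapses to the Z-ene-dione 7, in which the former furan oxygen has become the C3 ketone. The carbinol hydroxyl then adds to the aldehyde carbon in a 6-exo-trig hemiacetalisation, forming the O1–C6 bond and closing the pyran ring as lactol 8. This is the Achmatowicz rearrangement of a furfuryl alcohol, here with an aryl group on the carbinol carbon. The only new stereocentre is the anomeric C6, which forms as a mixture under thermodynamic control and is erased later; C2 keeps the configuration of 6 because none of its bonds is broken. The step needs oxidation of the furan in preference to the silylated guaiacyl ring, which the much higher nucleophilicity of a 2-alkylfuran toward NBS at 0 °C should secure. The bicarbonate/acetate buffer removes HBr so that the doubly activated carbinol is not ionised (no Piancatelli-type pathway), yet it is too weak a base to deprotonate C2–H next to the new ketone.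

Step 5
Reactants: 8 (2S)-2-Ar-6-hydroxy-2H-pyran-3(6H)-one
Product: 9 (2S,6R)-2-Ar-6-methoxy-2H-pyran-3(6H)-one (2,6-trans)
Conditions: CH(OMe)3, BF3·OEt2 (cat.), CH2Cl2, −30 → 0 °C
Reagents that add atoms: trimethyl orthoformate, COC(OC)OC
Why: Acid-catalysed acetal exchange through the C6 oxocarbenium ion (Fischer-type glycosidation with the orthoformate as methanol source and water scavenger) should favour the 2,6-trans anomer with axial methoxy through the anomeric effect, while the adjacent C3 carbonyl disfavours ionisation at the benzylic C2.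

Step 6
Reactants: 10 2-bromo-1,4-dimethoxybenzene
Product: 11 1-(4-bromo-2,5-dimethoxyphenyl)ethanone
Conditions: AcCl, AlCl3 (1.2 equiv), CH2Cl2, 0 °C
Reagents that add atoms: acetyl chloride, CC(=O)Cl
Why: Friedel–Crafts acetylation should occur para to bromine and ortho to a methoxy group, the one position activated by both substituents and not flanked by two of them.

Step 7
Reactants: 11 1-(4-bromo-2,5-dimethoxyphenyl)ethanone
Product: 12 1-(4-bromo-2,5-dihydroxyphenyl)ethanone
Conditions: BBr3 (3 equiv), CH2Cl2, −78 °C → rt; then H2O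
Reagents that add atoms: none
Why: Lewis acid-mediated demethylation with BBr3 cleaves both aryl methyl ethers, the one ortho to the acetyl group with chelation assistance, and leaves the aryl bromide and the ketone intact.

Step 8
Reactants: 12 1-(4-bromo-2,5-dihydroxyphenyl)ethanone; 13 ethynyltrimethylsilane
Product: 14 1-{2,5-dihydroxy-4-[(trimethylsilyl)ethynyl]phenyl}ethanone
Conditions: PdCl2(PPh3)2 (3 mol%), CuI (5 mol%), Et3N, THF, 50 °C, degassed
Reagents that add atoms: none
Why: Sonogashira coupling at an aryl bromide activated by the para acetyl group, run at moderate temperature so that the ortho-alkynylphenol does not cyclise prematurely and without air so that the hydroquinone is not oxidised.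

Step 9
Reactants: 14 1-{2,5-dihydroxy-4-[(trimethylsilyl)ethynyl]phenyl}ethanone
Product: 16 1-(5-hydroxy-1-benzofuran-6-yl)ethanone, via terminal alkyne 15 (not isolated)
Conditions: K2CO3, MeOH, rt; then CuI (10 mol%), Et3N, 65 °C
Reagents that add atoms: none
Why: Methanolysis frees the terminal alkyne and copper-promoted 5-endo-dig addition of the adjacent phenoxide to it (cycloisomerisation of an ortho-ethynylphenol) closes the furan ring, while the chelated hydroxyl para to it cannot reach the alkyne.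

Step 10
Reactants: 16 1-(5-hydroxy-1-benzofuran-6-yl)ethanone
Product: 19 1-(5-hydroxy-2-Bpin-1-benzofuran-6-yl)ethanone, via O-boryl benzofuran 17 (not isolated), via diboryl benzofuran 18 (not isolated)
Conditions: HBpin (1.1 equiv), THF, rt; then [Ir(OMe)(cod)]2 (1.5 mol%), dtbpy (3 mol%), B2pin2 (1.0 equiv), 50 °C; then MeOH
Reagents that add atoms: bis(pinacolato)diboron, CC1(C)OB(OC1(C)C)B1OC(C)(C)C(C)(C)O1
Why: Iridium-catalysed C–H borylation of a benzofuran is selective for the C2–H bond next to the ring oxygen, the phenol being masked in the flask as its O-Bpin ether that methanol removes on work-up, and the benzenoid C–H bonds at C4 and C7 each lie ortho to a substituent.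

Step 11
Reactants: 9 (2S,6R)-2-Ar-6-methoxy-2H-pyran-3(6H)-one; 19 1-(5-hydroxy-2-Bpin-1-benzofuran-6-yl)ethanone
Product: 20 (2S,5S,6R)-5-Bf-2-Ar-6-methoxyoxan-3-one
Conditions: [Rh(OH)(cod)]2 (3 mol%), 19 (1.5 equiv), dioxane/H2O (10:1), 40 °C
Reagents that add atoms: none
Why: Hayashi–Miyaura rhodium-catalysed 1,4-addition of a heteroarylboronate to a cyclic enone, in which the aryl–rhodium species should add to the enone β-carbon C5 anti to the neighbouring C6 methoxy group (substrate control; this centre is erased later) and the rhodium enolate is protonated by water under base-free conditions that spare the acidic C2–H.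

Step 12
Reactants: 20 (2S,5S,6R)-5-Bf-2-Ar-6-methoxyoxan-3-one
Product: 22 (2S,5S,6R)-5-Bf-2-Ar-6-methoxy-3-(methoxymethylidene)oxane (E/Z mixture), via potassium phenoxide 21 (not isolated)
Conditions: MeOCH2PPh3Cl (3.2 equiv), KHMDS (3.0 equiv), THF, 0 °C; then 20, −78 → 0 °C
Reagents that add atoms: (methoxymethyl)triphenylphosphonium chloride, COC[P+](c1ccccc1)(c1ccccc1)c1ccccc1.[Cl-]
Why: Wittig methoxymethylenation in which the first equivalent of ylide converts the phenol into its potassium phenoxide 21, making the ortho acetyl group a vinylogous carboxylate far less electrophilic than the α-alkoxy ketone at C3, so that olefination should occur at C3 only while the low temperature limits enolisation toward C2.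

Step 13
Reactants: 22 (2S,5S,6R)-5-Bf-2-Ar-6-methoxy-3-(methoxymethylidene)oxane
Product: 25 (2R,3R,5S,6R)-5-Bf-2-Ar-6-methoxyoxane-3-carbaldehyde (2,3-trans), via mercurio aldehyde 23 (not isolated), via aldehyde epimer mixture 24 (not isolated)
Conditions: Hg(OAc)2 (1.5 equiv), THF/H2O (10:1), 0 °C; then aq. KI; then DBU (2 equiv), CH2Cl2, 0 °C → rt
Reagents that add atoms: water, O
Why: Oxymercuration of the enol ether and iodide-induced demercuration hydrolyse it at neutral pH so that the C6 methyl acetal survives, and DBU then equilibrates the aldehyde through its enolate to the C2,C3-trans isomer (thermodynamic control of C3), in which formyl and aryl are both equatorial and the 1,3-diaxial clash of an axial formyl group with the axial C5 benzofuranyl group is avoided.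

Step 14
Reactants: 25 (2R,3R,5S,6R)-5-Bf-2-Ar-6-methoxyoxane-3-carbaldehyde
Product: 26 [(2R,3S,5S,6R)-5-Bf-2-Ar-6-methoxyoxan-3-yl]methanol
Conditions: NaBH4, MeOH/THF, −40 °C
Reagents that add atoms: none
Why: Chemoselective hydride reduction, since NaBH4 at low temperature reduces the aldehyde much faster than the hydrogen-bonded ortho-hydroxyaryl ketone and does not touch the C3 centre.

Step 15
Reactants: 26 [(2R,3S,5S,6R)-5-Bf-2-Ar-6-methoxyoxan-3-yl]methanol
Product: 27 [(2R,3S,5S,6R)-5-Bf-2-Ar-6-methoxyoxan-3-yl]methyl acetate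
Conditions: AcCl (1.2 equiv), 2,4,6-collidine, CH2Cl2, −78 → −40 °C
Reagents that add atoms: acetyl chloride, CC(=O)Cl
Why: Selective O-acylation of the unhindered primary alcohol, the chelated phenol being a poor nucleophile that collidine cannot deprotonate at this temperature.

Step 16
Reactants: 27 [(2R,3S,5S,6R)-5-Bf-2-Ar-6-methoxyoxan-3-yl]methyl acetate
Product: 30 [(2R,3S)-5-Bf-2-Ar-3,4-dihydro-2H-pyran-3-yl]methyl acetate, via silylated acetal 28 (not isolated), via silylated dihydropyran 29 (not isolated)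
Conditions: TMSOTf (2.5 equiv), iPr2NEt (4 equiv), CH2Cl2, −78 → −20 °C; then MeOH, NaHCO3
Reagents that add atoms: none
Why: Silyl triflate/amine conversion of an acetal into an enol ether, in which, after silylation of the phenol, TMSOTf ionises the C6 methoxy group to the ring oxocarbenium ion and the hindered amine removes the C5 proton (the only β-hydrogen, acidified by the benzofuran) to give the conjugated C5=C6 enol ether at low temperature and without free acid that could ionise the benzylic C2–O bond, the aryl TMS ether falling off in the methanolic work-up.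

Step 17
Reactants: 30 [(2R,3S)-5-Bf-2-Ar-3,4-dihydro-2H-pyran-3-yl]methyl acetate
Product: 31 propolis-benzofuran A, [(2R,3S)-5-(6-acetyl-5-hydroxy-1-benzofuran-2-yl)-2-(4-hydroxy-3-methoxyphenyl)-3,4-dihydro-2H-pyran-3-yl]methyl acetate
Conditions: TBAF (1.2 equiv), AcOH (1.2 equiv), THF, 0 °C
Reagents that add atoms: none
Why: Fluoride-mediated desilylation of the aryl silyl ether, buffered with acetic acid so that the liberated phenoxide does not attack the primary acetate or the enol ether.

**Compound list**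

1 | vanillin | COc1cc(C=O)ccc1O | starting material
2 | 4-(tert-butyldimethylsilyloxy)-3-methoxybenzaldehyde | COc1cc(C=O)ccc1O[Si](C)(C)C(C)(C)C | intermediate
3 | furan | c1ccoc1 | starting material
4 | 2-furyllithium | [Li]c1ccco1 | intermediate (not isolated)
5 | rac-[4-(tert-butyldimethylsilyloxy)-3-methoxyphenyl](furan-2-yl)methanol | COc1cc(C(O)c2ccco2)ccc1O[Si](C)(C)C(C)(C)C | intermediate
6 | (S)-[4-(tert-butyldimethylsilyloxy)-3-methoxyphenyl](furan-2-yl)methanol | COc1cc([C@H](O)c2ccco2)ccc1O[Si](C)(C)C(C)(C)C | intermediate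
7 | (2Z,5S)-5-[4-(tert-butyldimethylsilyloxy)-3-methoxyphenyl]-5-hydroxy-4-oxopent-2-enal | COc1cc([C@H](O)C(=O)/C=C\C=O)ccc1O[Si](C)(C)C(C)(C)C | intermediate (not isolated)
8 | (2S)-2-[4-(tert-butyldimethylsilyloxy)-3-methoxyphenyl]-6-hydroxy-2H-pyran-3(6H)-one, C6 anomers | COc1cc([C@@H]2OC(O)C=CC2=O)ccc1O[Si](C)(C)C(C)(C)C | intermediate
9 | (2S,6R)-2-[4-(tert-butyldimethylsilyloxy)-3-methoxyphenyl]-6-methoxy-2H-pyran-3(6H)-one (2,6-trans) | COc1cc([C@@H]2O[C@@H](OC)C=CC2=O)ccc1O[Si](C)(C)C(C)(C)C | intermediate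
10 | 2-bromo-1,4-dimethoxybenzene | COc1ccc(OC)c(Br)c1 | starting material
11 | 1-(4-bromo-2,5-dimethoxyphenyl)ethanone | CC(=O)c1cc(OC)c(Br)cc1OC | intermediate
12 | 1-(4-bromo-2,5-dihydroxyphenyl)ethanone | CC(=O)c1cc(O)c(Br)cc1O | intermediate
13 | ethynyltrimethylsilane | C#C[Si](C)(C)C | starting material
14 | 1-{2,5-dihydroxy-4-[(trimethylsilyl)ethynyl]phenyl}ethanone | CC(=O)c1cc(O)c(C#C[Si](C)(C)C)cc1O | intermediate
15 | 1-(4-ethynyl-2,5-dihydroxyphenyl)ethanone | CC(=O)c1cc(O)c(C#C)cc1O | intermediate (not isolated)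
16 | 1-(5-hydroxy-1-benzofuran-6-yl)ethanone | CC(=O)c1cc2occc2cc1O | intermediate
17 | 1-[5-(4,4,5,5-tetramethyl-1,3,2-dioxaborolan-2-yloxy)-1-benzofuran-6-yl]ethanone | CC(=O)c1cc2occc2cc1OB1OC(C)(C)C(C)(C)O1 | intermediate (not isolated)
18 | 1-[2-(4,4,5,5-tetramethyl-1,3,2-dioxaborolan-2-yl)-5-(4,4,5,5-tetramethyl-1,3,2-dioxaborolan-2-yloxy)-1-benzofuran-6-yl]ethanone | CC(=O)c1cc2oc(B3OC(C)(C)C(C)(C)O3)cc2cc1OB1OC(C)(C)C(C)(C)O1 | intermediate (not isolated)
19 | 1-[5-hydroxy-2-(4,4,5,5-tetramethyl-1,3,2-dioxaborolan-2-yl)-1-benzofuran-6-yl]ethanone | CC(=O)c1cc2oc(B3OC(C)(C)C(C)(C)O3)cc2cc1O | intermediate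
20 | (2S,5S,6R)-5-(6-acetyl-5-hydroxy-1-benzofuran-2-yl)-2-[4-(tert-butyldimethylsilyloxy)-3-methoxyphenyl]-6-methoxyoxan-3-one | COc1cc([C@@H]2O[C@@H](OC)[C@H](c3cc4cc(O)c(C(C)=O)cc4o3)CC2=O)ccc1O[Si](C)(C)C(C)(C)C | intermediate
21 | potassium phenoxide of 20 | COc1cc([C@@H]2O[C@@H](OC)[C@H](c3cc4cc([O-])c(C(C)=O)cc4o3)CC2=O)ccc1O[Si](C)(C)C(C)(C)C.[K+] | intermediate (not isolated)
22 | (2S,5S,6R)-5-(6-acetyl-5-hydroxy-1-benzofuran-2-yl)-2-[4-(tert-butyldimethylsilyloxy)-3-methoxyphenyl]-6-methoxy-3-(methoxymethylidene)oxane, E/Z mixture | COc1cc([C@@H]2O[C@@H](OC)[C@H](c3cc4cc(O)c(C(C)=O)cc4o3)CC2=COC)ccc1O[Si](C)(C)C(C)(C)C | intermediate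
23 | (2S,5S,6R)-3-(acetoxymercurio)-5-(6-acetyl-5-hydroxy-1-benzofuran-2-yl)-2-[4-(tert-butyldimethylsilyloxy)-3-methoxyphenyl]-6-methoxyoxane-3-carbaldehyde, C3 mixture | COc1cc([C@@H]2O[C@@H](OC)[C@H](c3cc4cc(O)c(C(C)=O)cc4o3)CC2(C=O)[Hg]OC(C)=O)ccc1O[Si](C)(C)C(C)(C)C | intermediate (not isolated)
24 | (2R,5S,6R)-5-(6-acetyl-5-hydroxy-1-benzofuran-2-yl)-2-[4-(tert-butyldimethylsilyloxy)-3-methoxyphenyl]-6-methoxyoxane-3-carbaldehyde, C3 epimers | COc1cc([C@@H]2O[C@@H](OC)[C@H](c3cc4cc(O)c(C(C)=O)cc4o3)CC2C=O)ccc1O[Si](C)(C)C(C)(C)C | intermediate (not isolated)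
25 | (2R,3R,5S,6R)-5-(6-acetyl-5-hydroxy-1-benzofuran-2-yl)-2-[4-(tert-butyldimethylsilyloxy)-3-methoxyphenyl]-6-methoxyoxane-3-carbaldehyde (2,3-trans) | COc1cc([C@@H]2O[C@@H](OC)[C@H](c3cc4cc(O)c(C(C)=O)cc4o3)C[C@H]2C=O)ccc1O[Si](C)(C)C(C)(C)C | intermediate
26 | [(2R,3S,5S,6R)-5-(6-acetyl-5-hydroxy-1-benzofuran-2-yl)-2-[4-(tert-butyldimethylsilyloxy)-3-methoxyphenyl]-6-methoxyoxan-3-yl]methanol | COc1cc([C@@H]2O[C@@H](OC)[C@H](c3cc4cc(O)c(C(C)=O)cc4o3)C[C@H]2CO)ccc1O[Si](C)(C)C(C)(C)C | intermediate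
27 | [(2R,3S,5S,6R)-5-(6-acetyl-5-hydroxy-1-benzofuran-2-yl)-2-[4-(tert-butyldimethylsilyloxy)-3-methoxyphenyl]-6-methoxyoxan-3-yl]methyl acetate | COc1cc([C@@H]2O[C@@H](OC)[C@H](c3cc4cc(O)c(C(C)=O)cc4o3)C[C@H]2COC(C)=O)ccc1O[Si](C)(C)C(C)(C)C | intermediate
28 | 27 with the benzofuran 5-hydroxyl as its trimethylsilyl ether | COc1cc([C@@H]2O[C@@H](OC)[C@H](c3cc4cc(O[Si](C)(C)C)c(C(C)=O)cc4o3)C[C@H]2COC(C)=O)ccc1O[Si](C)(C)C(C)(C)C | intermediate (not isolated)
29 | [(2R,3S)-5-[6-acetyl-5-(trimethylsilyloxy)-1-benzofuran-2-yl]-2-[4-(tert-butyldimethylsilyloxy)-3-methoxyphenyl]-3,4-dihydro-2H-pyran-3-yl]methyl acetate | COc1cc([C@@H]2OC=C(c3cc4cc(O[Si](C)(C)C)c(C(C)=O)cc4o3)C[C@H]2COC(C)=O)ccc1O[Si](C)(C)C(C)(C)C | intermediate (not isolated)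
30 | [(2R,3S)-5-(6-acetyl-5-hydroxy-1-benzofuran-2-yl)-2-[4-(tert-butyldimethylsilyloxy)-3-methoxyphenyl]-3,4-dihydro-2H-pyran-3-yl]methyl acetate | COc1cc([C@@H]2OC=C(c3cc4cc(O)c(C(C)=O)cc4o3)C[C@H]2COC(C)=O)ccc1O[Si](C)(C)C(C)(C)C | intermediate
31 | propolis-benzofuran A, [(2R,3S)-5-(6-acetyl-5-hydroxy-1-benzofuran-2-yl)-2-(4-hydroxy-3-methoxyphenyl)-3,4-dihydro-2H-pyran-3-yl]methyl acetate | COc1cc([C@@H]2OC=C(c3cc4cc(O)c(C(C)=O)cc4o3)C[C@H]2COC(C)=O)ccc1O | target

**Step count and risks**

Total steps: 17. Longest linear sequence: 12 steps (steps 1–5 and 11–17; the benzofuran branch, steps 6–10 and 11–17, is equally long).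

Steps most likely to fail:

Step 11. Protodeboronation of the 2-benzofuranylboronate may outrun transmetalation to rhodium, or carbometalation of the enone next to the acetal carbon may be too slow under the base-free conditions needed to protect C2–H. The fallback sets out from 9 and returns at 20, building the benzofuran on C5 instead of transferring it. Ni(acac)2/DIBAL-H-catalysed conjugate addition of the dimethylalkynylalane made from 13 (n-BuLi, then Me2AlCl) to the enone of 9 would give (2S,5S,6R)-2-Ar-6-methoxy-5-[(trimethylsilyl)ethynyl]oxan-3-one F1. AgNO3-catalysed C-desilylation in aqueous acetone would then free (2S,5S,6R)-2-Ar-5-ethynyl-6-methoxyoxan-3-one F2. Sonogashira coupling of F2 with bromophenol 12 (PdCl2(PPh3)2, CuI, Et3N, DMF, 60 °C), followed in the same flask by copper-promoted 5-endo-dig closure of the ortho hydroxyl onto the alkyne, would deliver 20.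

Step 12. The ylide may also olefinate the acetyl group if deactivation through the phenoxide is not sufficient, or it may act as a base and enolise the ketone toward C2, eroding that centre. The fallback sets out from 9 and returns at 27; it finishes C3 before the acetyl-bearing ring exists. Alkynyl ketone F1 (made from 9 as in the fallback for step 11) would be olefinated with Ph3P=CHOMe to (2S,5S,6R)-2-Ar-6-methoxy-3-(methoxymethylidene)-5-[(trimethylsilyl)ethynyl]oxane F3. Hg(OAc)2/KI hydrolysis and DBU equilibration would give the 2,3-trans aldehyde, (2R,3R,5S,6R)-2-Ar-6-methoxy-5-[(trimethylsilyl)ethynyl]oxane-3-carbaldehyde F4. NaBH4 would give the alcohol, [(2R,3S,5S,6R)-2-Ar-6-methoxy-5-[(trimethylsilyl)ethynyl]oxan-3-yl]methanol F5, and Ac2O/pyridine its acetate, [(2R,3S,5S,6R)-2-Ar-6-methoxy-5-[(trimethylsilyl)ethynyl]oxan-3-yl]methyl acetate F6. AgNO3-catalysed desilylation would give the terminal alkyne, [(2R,3S,5S,6R)-2-Ar-5-ethynyl-6-methoxyoxan-3-yl]methyl acetate F7, and Sonogashira coupling of F7 with 12 with in situ cyclisation would give 27.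

Step 16. Under the silyl triflate, ionisation of the benzylic C2–O1 bond or endocyclic cleavage of C6–O1 may compete with loss of the C5 proton, scrambling C2 or opening the ring. The fallback sets out from 27 and returns at 30; it replaces the cationic elimination by a thermal syn-elimination. Exchange of the C6 methoxy group for phenylthio (PhSH, BF3·OEt2, CH2Cl2, −40 °C) would give the axial thioglycoside, [(2R,3S,5S,6S)-5-Bf-2-Ar-6-(phenylsulfanyl)oxan-3-yl]methyl acetate F8. mCPBA at −78 °C would give the sulfoxide, [(2R,3S,5S)-5-Bf-2-Ar-6-(phenylsulfinyl)oxan-3-yl]methyl acetate F9. Thermolysis (toluene, 90 °C, iPr2NEt) would expel benzenesulfenic acid through the cis C5–H and give 30.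

**Further compounds**

F1 | step 11 | (2S,5S,6R)-2-[4-(tert-butyldimethylsilyloxy)-3-methoxyphenyl]-6-methoxy-5-[(trimethylsilyl)ethynyl]oxan-3-one | COc1cc([C@@H]2O[C@@H](OC)[C@H](C#C[Si](C)(C)C)CC2=O)ccc1O[Si](C)(C)C(C)(C)C
F2 | step 11 | (2S,5S,6R)-2-[4-(tert-butyldimethylsilyloxy)-3-methoxyphenyl]-5-ethynyl-6-methoxyoxan-3-one | COc1cc([C@@H]2O[C@@H](OC)[C@H](C#C)CC2=O)ccc1O[Si](C)(C)C(C)(C)C
F3 | step 12 | (2S,5S,6R)-2-[4-(tert-butyldimethylsilyloxy)-3-methoxyphenyl]-6-methoxy-3-(methoxymethylidene)-5-[(trimethylsilyl)ethynyl]oxane, E/Z mixture | COc1cc([C@@H]2O[C@@H](OC)[C@H](C#C[Si](C)(C)C)CC2=COC)ccc1O[Si](C)(C)C(C)(C)C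
F4 | step 12 | (2R,3R,5S,6R)-2-[4-(tert-butyldimethylsilyloxy)-3-methoxyphenyl]-6-methoxy-5-[(trimethylsilyl)ethynyl]oxane-3-carbaldehyde | COc1cc([C@@H]2O[C@@H](OC)[C@H](C#C[Si](C)(C)C)C[C@H]2C=O)ccc1O[Si](C)(C)C(C)(C)C
F5 | step 12 | [(2R,3S,5S,6R)-2-[4-(tert-butyldimethylsilyloxy)-3-methoxyphenyl]-6-methoxy-5-[(trimethylsilyl)ethynyl]oxan-3-yl]methanol | COc1cc([C@@H]2O[C@@H](OC)[C@H](C#C[Si](C)(C)C)C[C@H]2CO)ccc1O[Si](C)(C)C(C)(C)C
F6 | step 12 | [(2R,3S,5S,6R)-2-[4-(tert-butyldimethylsilyloxy)-3-methoxyphenyl]-6-methoxy-5-[(trimethylsilyl)ethynyl]oxan-3-yl]methyl acetate | COc1cc([C@@H]2O[C@@H](OC)[C@H](C#C[Si](C)(C)C)C[C@H]2COC(C)=O)ccc1O[Si](C)(C)C(C)(C)C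
F7 | step 12 | [(2R,3S,5S,6R)-2-[4-(tert-butyldimethylsilyloxy)-3-methoxyphenyl]-5-ethynyl-6-methoxyoxan-3-yl]methyl acetate | COc1cc([C@@H]2O[C@@H](OC)[C@H](C#C)C[C@H]2COC(C)=O)ccc1O[Si](C)(C)C(C)(C)C
F8 | step 16 | [(2R,3S,5S,6S)-5-(6-acetyl-5-hydroxy-1-benzofuran-2-yl)-2-[4-(tert-butyldimethylsilyloxy)-3-methoxyphenyl]-6-(phenylsulfanyl)oxan-3-yl]methyl acetate | COc1cc([C@@H]2O[C@@H](Sc5ccccc5)[C@H](c3cc4cc(O)c(C(C)=O)cc4o3)C[C@H]2COC(C)=O)ccc1O[Si](C)(C)C(C)(C)C
F9 | step 16 | [(2R,3S,5S)-5-(6-acetyl-5-hydroxy-1-benzofuran-2-yl)-2-[4-(tert-butyldimethylsilyloxy)-3-methoxyphenyl]-6-(phenylsulfinyl)oxan-3-yl]methyl acetate, sulfur epimers | COc1cc([C@@H]2O[C@@H](S(=O)c5ccccc5)[C@H](c3cc4cc(O)c(C(C)=O)cc4o3)C[C@H]2COC(C)=O)ccc1O[Si](C)(C)C(C)(C)C
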